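| setting | gamma | epsilon | green | blue |
|---|---|---|---|---|
| substrate | 0.066 M | 0.066 M | 0.066 M | 0.066 M |
| coupling partner | 1.05 equiv | 1.05 equiv | 1.05 equiv | 1.05 equiv |
| free catalyst | 7 mol% | 11 mol% | 5 mol% | 5 mol% |
| second catalyst | 0.2 mol% | 0.2 mol% | 0.2 mol% | 0.2 mol% |
| remark | run made earlier | run made earlier |  |  |
| time |  |  | 10 min | 12 min |

- gamma (time / min: intermediate / %, substrate / %, product / %): 2.00: 2.2, 86.9, 9.0; 4.00: 3.1, 80.0, 17.4; 6.00: 1.9, 74.6, 22.8; 8.00: 1.9, 69.1, 30.1; 10.0: 1.9, 63.3, 33.7; 12.0: 2.4, 57.9, 38.8
- epsilon (time / min: intermediate / %, substrate / %, product / %): 0.833: 5.0, 91.1, 4.1; 2.50: 3.3, 80.1, 15.0; 4.00: 3.4, 74.8, 22.3; 6.00: 2.8, 66.8, 30.8; 10.0: 2.4, 54.8, 42.7; 12.0: 2.2, 49.2, 48.5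

(standard deviation of a reading: 0.5 percentage points)



- which of these there is most of at the end, counted by the substrate in it, green (intermediate / product / substrate)
- which of these there is most of at the end, counted by the substrate in it, blue (intermediate / product / substrate)
- final amount of the leader among these, as a percentage of the substrate charged, in green
- final amount of the leader among these, as a percentage of the substrate charged, in blue

**Order read.** The epsilon run, with more free catalyst than gamma, loses substrate with a pseudo-first-order constant of 0.0524 min⁻¹ against 0.0404 min⁻¹ from 4.00 min on, so 1.30 times as fast on 1.57 times the charge. Dividing the logarithms of those two ratios gives 0.573, the working order in catalyst charge. It is a reading, with the scatter of the readings in it, but it lies nearer a root than a proportion.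

**Your flasks.** Green and blue carry 5 mol% of free catalyst, so I scale gamma's constant down to 0.0333 min⁻¹. Gamma's late line runs back to 94.0% at the start. My reckoning, then: substrate leads, with 67.4% in green and 63.0% in blue.

**Leave alone.** Don't raise the free catalyst to hurry things: by this order, a factor 2 in the charge buys a factor 1.49 in the constant.

**The forecast.** It names substrate for both, with 68% (64.5% to 71%) in green and 62.5% (58.5% to 66%) in blue, on “a weak dependence on free catalyst”.

**The result.** Substrate leads both: 69.6% in green, 65.6% in blue.

    substrate + free catalyst ⇌ free catalyst + intermediate (K = 2.10, k = 18.0 M⁻¹ min⁻¹)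
    coupling partner + second catalyst + intermediate → second catalyst + product (k = 1.90 × 10⁵ M⁻² min⁻¹)
    2 free catalyst ⇌ resting dimer (K = 290 M⁻¹, k = 38.0 M⁻¹ min⁻¹)

**One reason.** Green keeps its substrate partly through the resting dimer, an off-cycle resting state, and partly through the short time: without the dimer step it ends at 55.9%, and by 100 min it holds 5.12%. Between 5.00 min and 10.0 min green loses substrate with a constant of 0.0312 min⁻¹, a little below the 0.0333 min⁻¹ scaled by the working order. Green's neighbour charged with 0.26 M of substrate keeps the loadings, so its charged c(free catalyst) rises in the same ratio; over green's time, the working order scales green's logarithmic loss to 45.2% of the substrate charged, and that flask holds 42.1%.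

The data stem from a simulated flask with constants of no real substance, noise included.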